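- 2.33 is how many times more enzyme-hours Friday's gets than Saturday's. An enzyme-hour is the whole charge of free enzyme working for an hour, and 3 portions 1.5 h apart wait 1.5 h on average, so Saturday's counts 0.150 mM·h and Friday's counts 0.350 mM·h, more than Saturday's.

| flask | starting material | gas | free enzyme | remark | time |
|---|---|---|---|---|---|
| summer | 0.10 M | 65 mM (held) | 0.10 mM (in portions, 3) | run made earlier; portions every 1.5 h |  |
| winter | 0.15 M | 65 mM (held) | 0.10 mM (in portions, 3) | run made earlier; portions every 1.5 h |  |
| Saturday's | 0.20 M | 65 mM | 0.10 mM | everything together at the start | 1.5 h |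
| Friday's | 0.20 M | 65 mM (held) | 0.10 mM (in portions, 3) | the portions of free enzyme follow each other after 1.5 h, the first at the start | 5.0 h |

- summer (time / h: target / %, starting material / %): 1.00: 7.6, 92.5; 2.00: 21.8, 77.7; 3.00: 38.6, 60.9; 4.00: 61.0, 39.3; 5.00: 77.1, 22.8
- winter (time / h: target / %, starting material / %): 1.00: 5.2, 94.3; 2.00: 15.9, 84.0; 3.00: 28.7, 70.8; 4.00: 46.5, 53.8; 5.00: 61.4, 38.2

(standard deviation of a reading: 0.3 percentage points)

- the winner by amount of target, in percent of the starting material charged; "neither" if no more than 2 percentage points parts them (Saturday's / Friday's / neither)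
- how much target is there at the end, in percent of the starting material charged: Saturday's
- how much target is there at the end, in percent of the starting material charged: Friday's

- at the start none of the gas is in solution

- The summer and winter runs follow Friday's schedule, so I divide their final target by the same enzyme-hours. This turnover frequency reads 220 h⁻¹ in summer and 263 h⁻¹ in winter.
- In logarithms, the slope of turnover against starting material is 0.438, an apparent order. Carrying that slope to 0.20 M gives 299 h⁻¹, my turnover per enzyme-hour at Friday's and Saturday's charge. So I expect 52.2 % for Friday's.
- Saturday's has two extremes. At 299 h⁻¹ throughout it gives 22.4 %. At the winter run's first-hour turnover, 234 h⁻¹, read while gas was just starting to enter, it gives 17.6 %.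
- I place Saturday's between them, nearer the low end, because in my reckoning the slow first hour outlasts the 0.500 h after it. Weighting the two by time, I commit to 19.2 %.
- The winner comes cheaply: at 234 h⁻¹ my reckoning for Friday's still gives 40.9 %, above my upper extreme for Saturday's.
- The forecast says Friday's, with 16.5 % for Saturday's and 51 % for Friday's, reasoning that “The rate therefore saturates in starting material”. My Saturday's figure stands above its number, and my Friday's figure stands above its number too.
- The simulation gives Friday's: 50.1 % for Friday's and 18.7 % for Saturday's.

    second complex → free enzyme + target (k = 5200 h⁻¹)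
    first complex ⇌ loaded enzyme + first product (K = 0.140 M, k = 640 h⁻¹)
    second substrate + loaded enzyme ⇌ second complex (K = 13.0 M⁻¹, k = 63000 M⁻¹ h⁻¹)
    gas ⇌ second substrate, rate k4*(csat - [second substrate]) (kL = 1.10 h⁻¹)
    starting material + free enzyme ⇌ first complex (K = 21.0 M⁻¹, k = 90000 M⁻¹ h⁻¹)

- In Saturday's the gas passes into second substrate, 0.0248 M at 0.750 h and 0.0330 M at 1.50 h, below saturation at 65 mM, while first complex holds 51.3 % of the catalyst charged. In Friday's second substrate stands at 0.0453 M at 2.50 h and 0.0418 M at 5.00 h, and the flask's final target gives a turnover frequency of 286 h⁻¹ against my 299 h⁻¹. For the neighbour of Saturday's with 6.0 × 10⁻⁵ M of free enzyme, scaling my reckoning by enzyme-hours gives 11.5 %, and that flask gives 12.1 %.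

(The runs were computed for substances that don't exist; noise was put on by code.)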